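**Retrosynthetic overview**

1. Locants: ring C1 (side chain), C2 (OH), C3–C4 (oxirane, CH3 on C4), C5 (C=O), C6 (OAc); chain C7 (on C1), C8 (=CH2), C9 (angelate carbinol).
2. Feature: the C3=C4 bond of the 2-methylcyclohex-2-enone (C5=O, C4–CH3) behind the epoxy ketone is the aldol-condensation retron of a C5 ethyl ketone and a C3 aldehyde. Joining C3 to C5 as an alkene gives a 1-ethylcyclopentene (ring atoms C1, C2, C3, C5, C6) that already holds the all-trans C6/C1/C2 triad.
3. Late disconnections: C2–OH and C6–OAc (silyl ethers), oxirane (enone plus peroxide anti to C2–O), C9 ester, C7–C9 (alkenyl iodide plus 4-methylpent-3-enal, Ni/Cr), C7–I (terminal alkyne).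
4. Early disconnections: C5–ethyl (enol triflate cross-coupling), C6–O (Rubottom oxidation), C1–alkynyl (anti conjugate addition to (R)-4-silyloxycyclopentenone).
5. Ring order: chiral-pool cyclopentane, then the six-membered carbocycle by cleavage and aldol re-closure (step 6), then the oxirane (step 12).

Key step: step 6

Remarks on the chemistry:
- Intermediates are described with the target locants. The five-membered compounds contain C1, C2, C3, C5 and C6 only; C4 arrives as the CH2 of the ethyl group.
- Assumption: the valinol-derived oxazoline–sulfonamide ligand of step 10 is taken in the enantiomeric form that favours the 9S carbinol. Its sense of induction would be assigned on first use (MTPA esters) and the antipode taken if required.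

**Route**

Step 1
Reactants: 1 (R)-4-(tert-butyldimethylsilyloxy)cyclopent-2-en-1-one; 2 ethynyltrimethylsilane
Product: 5 trimethylsilyl enol ether (C5(OSiMe3)=C6; C1 trimethylsilylethynyl trans to C2 OTBS), via lithium trimethylsilylacetylide 3 (not isolated), via trimethylsilylethynylzinc bromide 4 (not isolated)
Conditions: 2, n-BuLi, THF, –78 °C; ZnBr2, Et2O, 0 °C; then 1, TMSOTf, –40 °C; Et3N, pentane, filtration
Reagents that add atoms: trimethylsilyl triflate C[Si](C)(C)OS(=O)(=O)C(F)(F)F
Why: Silyl-triflate-promoted conjugate addition of an alkynylzinc halide to an enone: TMSOTf activates the enone and traps the enolate as the C5=C6 silyl enol ether, and the alkynyl group enters C1 on the face opposite the adjacent C2 silyloxy group, which should set C1 trans to C2 as is general for 4-silyloxycyclopent-2-enones.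

Step 2
Reactants: 5 trimethylsilyl enol ether
Product: 7 C6 hydroxy ketone (C5 ketone; C6 OH trans to the C1 alkynyl group and cis to C2 OTBS), via C6 trimethylsilyloxy ketone 6 (not isolated)
Conditions: mCPBA, NaHCO3, CH2Cl2, –20 → 0 °C; then 10% aq citric acid, THF, 0 °C
Reagents that add atoms: 3-chloroperbenzoic acid OOC(=O)c1cccc(Cl)c1
Why: Rubottom oxidation: the peracid transfers oxygen to the electron-rich enol ether on the face opposite the adjacent C1 alkynyl substituent, 1,4-silyl migration gives silyloxy ketone 6 and mild acid frees the C6 hydroxyl trans to C1 (a minor cis isomer, if formed, could be equilibrated later at the cyclohexenone stage, where C6 is alpha to the ketone and trans is the stable arrangement).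

Step 3
Reactants: 7 C6 hydroxy ketone
Product: 8 C6 triethylsilyloxy ketone
Conditions: TESCl, imidazole, DMF, 0 °C
Reagents that add atoms: chlorotriethylsilane CC[Si](Cl)(CC)CC
Why: Standard silylation of a secondary alcohol under conditions too mild to enolise the ketone, so C6 and the beta-silyloxy ketone are left as they are.

Step 4
Reactants: 8 C6 triethylsilyloxy ketone
Product: 10 enol triflate (C5(OTf)=C3), via lithium enolate 9 (not isolated)
Conditions: LiHMDS, THF, –78 °C; then N-(5-chloro-2-pyridyl)triflimide, –78 °C
Reagents that add atoms: N-(5-chloropyridin-2-yl)-bis(trifluoromethanesulfonyl)imide O=S(=O)(N(c1ccc(Cl)cn1)S(=O)(=O)C(F)(F)F)C(F)(F)F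
Why: Kinetic enolisation and O-triflation: the hindered amide base removes a proton from the C3 methylene (C6–H is tertiary and oxygen-substituted), and the lithium enolate is trapped at –78 °C by the reactive pyridyl triflimide before it can expel the C2 silyloxy group by E1cB.

Step 5
Reactants: 10 enol triflate
Product: 11 1-ethylcyclopentene (C5 ethyl; C3=C5; C6 OTES; C1 silylalkynyl; C2 OTBS)
Conditions: EtMgBr, Fe(acac)3 (5 mol %), THF/NMP, –30 °C
Reagents that add atoms: ethylmagnesium bromide CC[Mg]Br
Why: Iron-catalysed cross-coupling of an alkenyl triflate with an alkyl Grignard reagent is fast at –30 °C, is not troubled by beta-hydride elimination with EtMgBr and leaves silyl ethers and the silyl-capped alkyne alone.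

Step 6
Reactants: 11 1-ethylcyclopentene; 12 ozone
Product: 16 2-methylcyclohex-2-enone (C5 ketone; C3=C4; C4 methyl; C6 OTES; C1 silylalkynyl; C2 OTBS), via secondary ozonide 13 (not isolated), via keto aldehyde 14 (not isolated), via aldol adduct 15 (not isolated)
Conditions: 12 (O3), CH2Cl2, Sudan Red 7B (indicator), –78 °C; Me2S, –78 °C → rt; concentrate; piperidine/AcOH (piperidinium acetate, 0.3 equiv), 4 Å MS, toluene, rt → 45 °C
Reagents that add atoms: none
Why: Ozone adds to the electron-rich trisubstituted C3=C5 ring alkene and the adduct rearranges to ozonide 13, which Me2S reduces to keto aldehyde 14; the buffered amine salt then enolises the C5 ethyl ketone toward its CH2 (the future C4), which adds to the C3 aldehyde to give aldol 15, and loss of water gives the C3=C4 enone. The closest known reaction type is ozonolysis of a 1-alkylcycloalkene followed by intramolecular aldol condensation of the keto aldehyde, a one-carbon ring enlargement to a 2-alkylcycloalk-2-enone. The six-membered ring closes in a 6-(enolendo)-exo-trig aldol, since both enolate carbons C4 and C5 lie in the new ring; enolisation of the ketone toward C6 or of the aldehyde toward C2 could only close strained four-membered rings reversibly. No stereocentre is created in the product: the transient centres C3 and C4 of 15 are erased on dehydration, and C6, C1 and C2 are carried through from 11. The step needs cleavage of the ring alkene only, which its much higher reactivity toward ozone than the silyl-capped alkyne, the low temperature and the indicator end point should secure. It also needs retention at C2 while alpha to the aldehyde, which the weakly acidic amine salt and the bulky OTBS group should secure, while C6 already sits in its stable trans arrangement.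

Step 7
Reactants: 16 2-methylcyclohex-2-enone
Product: 17 terminal alkyne (C1 ethynyl)
Conditions: K2CO3 (0.2 equiv), MeOH, 0 °C
Reagents that add atoms: none
Why: Base-catalysed methanolysis of the C(sp)–Si bond (protodesilylation) is much faster than cleavage of the secondary TES and TBS ethers, and C6, the only enolisable centre, already has its stable configuration.

Step 8
Reactants: 17 terminal alkyne
Product: 19 alkenyl iodide (C7 iodo; C7=C8H2), via (Z)-2-iodoalkenyl-9-BBN 18 (not isolated)
Conditions: B-I-9-BBN, pentane/CH2Cl2, –20 °C; AcOH, 0 °C; aq NaHCO3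
Reagents that add atoms: B-iodo-9-borabicyclo[3.3.1]nonane IB1C2CCCC1CCC2
Why: Iodoboration–protodeboronation: the iodoborane adds syn across the terminal alkyne with iodine on the internal carbon C7 (Markovnikov) and acetic acid cleaves the C8–B bond, leaving the 2-iodo-1-alkene, while the s-trans, alpha-methylated ring enone cannot engage the borane in a cyclic conjugate addition.

Step 9
Reactants: 20 4-methylpent-3-en-1-ol
Product: 21 4-methylpent-3-enal (kept cold in solution and used at once)
Conditions: DMP, NaHCO3, CH2Cl2, 0 °C
Reagents that add atoms: none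
Why: Dess–Martin oxidation of a primary alcohol under bicarbonate buffering stops at the aldehyde and is mild enough not to move the beta,gamma double bond into conjugation.

Step 10
Reactants: 19 alkenyl iodide; 21 4-methylpent-3-enal
Product: 22 (9S) allylic alcohol (C7–C9 bond; C9 OH; enone and both silyl ethers retained)
Conditions: CrCl2 (4 equiv), oxazoline–sulfonamide ligand (4.4 equiv), Et3N, THF, rt; then NiCl2 (5 mol %), 19, 21 (2.5 equiv), rt
Reagents that add atoms: none
Why: Nozaki–Hiyama–Kishi coupling: zerovalent nickel inserts into the C7–I bond, transmetalation gives an alkenylchromium species (trivalent chromium) that adds to the aldehyde but not to the hindered ring ketone, and the chiral sulfonamide ligand on chromium selects the aldehyde face (reagent control) to set C9 as S.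

Step 11
Reactants: 22 (9S) allylic alcohol; 23 angelic acid
Product: 25 C9 angelate, via mixed anhydride 24 (not isolated)
Conditions: 23, 2,4,6-trichlorobenzoyl chloride, Et3N, toluene, rt; then 22, 75 °C
Reagents that add atoms: none
Why: Yamaguchi-type esterification through the mixed 2,4,6-trichlorobenzoic anhydride, run without DMAP, acylates the hindered allylic alcohol with retention at C9 and avoids the nucleophile-induced isomerisation of the angelate to the tiglate.

Step 12
Reactants: 25 C9 angelate
Product: 26 epoxy ketone (C3–C4 oxirane anti to C2 OTBS and syn to the C1 side chain)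
Conditions: TBHP (decane), DBU, CH2Cl2, 0 °C → rt
Reagents that add atoms: tert-butyl hydroperoxide CC(C)(C)OO
Why: Weitz–Scheffer nucleophilic epoxidation: the peroxide anion adds to C3 of the enone on the face opposite the adjacent C2 OTBS group and the enolate closes onto oxygen, so C3 and C4 are set together anti to C2–O, while the isolated alkenes and the less electrophilic angelate should not react.

Step 13
Reactants: 26 epoxy ketone
Product: 27 C6 alcohol (C2 OTBS retained)
Conditions: HF·pyridine, pyridine, THF, 0 °C
Reagents that add atoms: none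
Why: Buffered HF·pyridine removes the more labile triethylsilyl ether far faster than the tert-butyldimethylsilyl ether (selective desilylation), and the mildly acidic medium should leave the electron-poor oxirane and the ester alone.

Step 14
Reactants: 27 C6 alcohol
Product: 28 C6 acetate
Conditions: Ac2O, pyridine, DMAP (cat.), CH2Cl2, 0 °C
Reagents that add atoms: acetic anhydride CC(=O)OC(C)=O
Why: DMAP-catalysed acetylation of the alpha-hydroxy ketone is fast at 0 °C under conditions too weakly basic to epimerise C6.

Step 15
Reactants: 28 C6 acetate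
Product: 29 target (C2 OH free)
Conditions: HF·pyridine, THF, 0 °C → rt
Reagents that add atoms: none
Why: Fluoride cleavage of the Si–O bond under acidic HF·pyridine (desilylation) avoids alkoxide formation at C2, and with it Payne rearrangement of the anti epoxy alcohol and acetyl migration from C6.

**Compound list**

1 | (R)-4-(tert-butyldimethylsilyloxy)cyclopent-2-en-1-one | O=C1C=C[C@H](O[Si](C)(C)C(C)(C)C)C1 | starting material
2 | ethynyltrimethylsilane | C#C[Si](C)(C)C | starting material
3 | lithium trimethylsilylacetylide (not isolated) | [Li]C#C[Si](C)(C)C | intermediate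
4 | trimethylsilylethynylzinc bromide (not isolated) | Br[Zn]C#C[Si](C)(C)C | intermediate
5 | trimethylsilyl enol ether, C5(OSiMe3)=C6, C1 alkynyl trans to C2 OTBS | C[Si](C)(C)C#C[C@H]1[C@H](O[Si](C)(C)C(C)(C)C)CC(O[Si](C)(C)C)=C1 | intermediate
6 | C6 trimethylsilyloxy ketone (not isolated) | C[Si](C)(C)C#C[C@H]1[C@H](O[Si](C)(C)C(C)(C)C)CC(=O)[C@@H]1O[Si](C)(C)C | intermediate
7 | C6 hydroxy ketone, C6 OH trans to C1 alkynyl | C[Si](C)(C)C#C[C@H]1[C@H](O[Si](C)(C)C(C)(C)C)CC(=O)[C@@H]1O | intermediate
8 | C6 triethylsilyloxy ketone | C[Si](C)(C)C#C[C@H]1[C@H](O[Si](C)(C)C(C)(C)C)CC(=O)[C@@H]1O[Si](CC)(CC)CC | intermediate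
9 | lithium enolate, C5(OLi)=C3 (not isolated) | C[Si](C)(C)C#C[C@H]1[C@H](O[Si](C)(C)C(C)(C)C)C=C(O[Li])[C@@H]1O[Si](CC)(CC)CC | intermediate
10 | enol triflate, C5(OTf)=C3 | C[Si](C)(C)C#C[C@H]1[C@H](O[Si](C)(C)C(C)(C)C)C=C(OS(=O)(=O)C(F)(F)F)[C@@H]1O[Si](CC)(CC)CC | intermediate
11 | 1-ethylcyclopentene (key-step precursor), C5 ethyl, C3=C5, all-trans C6/C1/C2 | C[Si](C)(C)C#C[C@H]1[C@H](O[Si](C)(C)C(C)(C)C)C=C(CC)[C@@H]1O[Si](CC)(CC)CC | intermediate
12 | ozone | [O-][O+]=O | starting material
13 | secondary ozonide across C3 and C5 (mixture at C3/C5; not isolated) | C[Si](C)(C)C#C[C@H]1[C@H](O[Si](C)(C)C(C)(C)C)C2OOC(CC)(O2)[C@@H]1O[Si](CC)(CC)CC | intermediate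
14 | keto aldehyde, C3 aldehyde and C5 ethyl ketone (not isolated) | C[Si](C)(C)C#C[C@@H]([C@H](O[Si](C)(C)C(C)(C)C)C=O)[C@@H](O[Si](CC)(CC)CC)C(=O)CC | intermediate
15 | aldol adduct, C3 OH and C4 methyl (epimers at C3/C4; not isolated) | C[Si](C)(C)C#C[C@H]1[C@H](O[Si](C)(C)C(C)(C)C)C(O)C(C)C(=O)[C@@H]1O[Si](CC)(CC)CC | intermediate
16 | 2-methylcyclohex-2-enone (key-step product) | C[Si](C)(C)C#C[C@H]1[C@H](O[Si](C)(C)C(C)(C)C)C=C(C)C(=O)[C@@H]1O[Si](CC)(CC)CC | intermediate
17 | terminal alkyne | C#C[C@H]1[C@H](O[Si](C)(C)C(C)(C)C)C=C(C)C(=O)[C@@H]1O[Si](CC)(CC)CC | intermediate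
18 | (Z)-2-iodoalkenyl-9-BBN (not isolated) | I/C(=C\B1C2CCCC1CCC2)[C@H]1[C@H](O[Si](C)(C)C(C)(C)C)C=C(C)C(=O)[C@@H]1O[Si](CC)(CC)CC | intermediate
19 | alkenyl iodide, C7 iodo | C=C(I)[C@H]1[C@H](O[Si](C)(C)C(C)(C)C)C=C(C)C(=O)[C@@H]1O[Si](CC)(CC)CC | intermediate
20 | 4-methylpent-3-en-1-ol | CC(C)=CCCO | starting material
21 | 4-methylpent-3-enal | CC(C)=CCC=O | intermediate
22 | (9S) allylic alcohol | C=C([C@H]1[C@H](O[Si](C)(C)C(C)(C)C)C=C(C)C(=O)[C@@H]1O[Si](CC)(CC)CC)[C@H](CC=C(C)C)O | intermediate
23 | angelic acid, (Z)-2-methylbut-2-enoic acid | C/C=C(/C)C(=O)O | starting material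
24 | angelic 2,4,6-trichlorobenzoic mixed anhydride (not isolated) | C/C=C(/C)C(=O)OC(=O)c1c(Cl)cc(Cl)cc1Cl | intermediate
25 | C9 angelate of the enone | C=C([C@H]1[C@H](O[Si](C)(C)C(C)(C)C)C=C(C)C(=O)[C@@H]1O[Si](CC)(CC)CC)[C@H](CC=C(C)C)OC(=O)/C(C)=C\C | intermediate
26 | epoxy ketone, oxirane anti to C2 OTBS | C=C([C@H]1[C@H](O[Si](C)(C)C(C)(C)C)[C@H]2O[C@@]2(C)C(=O)[C@@H]1O[Si](CC)(CC)CC)[C@H](CC=C(C)C)OC(=O)/C(C)=C\C | intermediate
27 | C6 alcohol | C=C([C@H]1[C@H](O[Si](C)(C)C(C)(C)C)[C@H]2O[C@@]2(C)C(=O)[C@@H]1O)[C@H](CC=C(C)C)OC(=O)/C(C)=C\C | intermediate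
28 | C6 acetate | C=C([C@H]1[C@H](O[Si](C)(C)C(C)(C)C)[C@H]2O[C@@]2(C)C(=O)[C@@H]1OC(C)=O)[C@H](CC=C(C)C)OC(=O)/C(C)=C\C | intermediate
29 | CNP0272666.1, (1S,2S,3R,4R,6R,9S) in the locants used here | C=C([C@H]1[C@H](O)[C@H]2O[C@@]2(C)C(=O)[C@@H]1OC(C)=O)[C@H](CC=C(C)C)OC(=O)/C(C)=C\C | target

**Step count and risks**

Total step count: 15. Longest linear sequence: 14 steps (steps 1–8 and 10–15, from 1 to 29); step 9 is a one-step branch.

The three steps most likely to fail:

First, step 6. Ozone may begin to oxidise the silylalkyne before the ring alkene is consumed. During the amine-salt condensation, C2 may epimerise through the enol or enamine of the aldehyde, or silanol may be lost toward an aromatic ring. The fallback sets out from 11 and comes back at 16. Catalytic OsO4 with NMO (acetone/water) should dihydroxylate only the ring alkene, on the face anti to the two allylic silyloxy groups, to give cis-diol F1. NaIO4 cleaves F1 to keto aldehyde 14, which is now isolated. Soft enolisation of the ethyl ketone with Bu2BOTf and iPr2NEt at –78 °C gives dibutylboron enolate F2, which closes onto the aldehyde without any free amine; after a pH 7 buffer/MeOH/H2O2 work-up, aldol 15 is isolated. Mesylation (MsCl, Et3N, 0 °C) gives mesylate F3, and DBU eliminates it to enone 16.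

Second, step 8. The Lewis-acidic iodoborane may cleave the triethylsilyl ether or deliver iodide to the enone in competition with iodoboration of the alkyne. The fallback sets out from 17 and comes back at 19. Markovnikov hydrosilylation of the terminal alkyne with benzyldimethylsilane, catalysed by [Cp*Ru(MeCN)3]PF6 (CH2Cl2, 0 °C → rt), should give alpha-vinylsilane F4. Iododesilylation with N-iodosuccinimide in hexafluoroisopropanol buffered with 2,6-lutidine (0 °C) then gives alkenyl iodide 19.

Third, step 10. Facial selection at the aldehyde may be poor with so hindered an alkenylchromium partner, giving a mixture at C9. The fallback sets out from 19 and comes back at 25. The coupling is run without the chiral ligand (CrCl2, NiCl2 cat., DMSO, rt) and the C9 epimers are separated. The 9S alcohol 22 goes through step 11. The 9R alcohol F5 is esterified with angelic acid 23 under Mitsunobu conditions (PPh3, DIAD, toluene, 0 °C), with inversion at C9, to give angelate 25.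

**Further compounds**

F1 | step 6 | cis-diol at C3 and C5 of the ethylcyclopentane (hydroxyls anti to the silyloxy groups) | C[Si](C)(C)C#C[C@H]1[C@H](O[Si](C)(C)C(C)(C)C)[C@@H](O)[C@](O)(CC)[C@@H]1O[Si](CC)(CC)CC
F2 | step 6 | dibutylboron (Z)-enolate of keto aldehyde 14 (C5(OBBu2)=C4) | C[Si](C)(C)C#C[C@@H]([C@H](O[Si](C)(C)C(C)(C)C)C=O)[C@@H](O[Si](CC)(CC)CC)/C(OB(CCCC)CCCC)=C/C
F3 | step 6 | C3 mesylate of aldol 15 (epimers at C3/C4) | C[Si](C)(C)C#C[C@H]1[C@H](O[Si](C)(C)C(C)(C)C)C(OS(C)(=O)=O)C(C)C(=O)[C@@H]1O[Si](CC)(CC)CC
F4 | step 8 | alpha-vinylsilane (C7 benzyldimethylsilyl; C7=C8H2) | C=C([Si](C)(C)Cc1ccccc1)[C@H]1[C@H](O[Si](C)(C)C(C)(C)C)C=C(C)C(=O)[C@@H]1O[Si](CC)(CC)CC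
F5 | step 10 | (9R) allylic alcohol, C9 epimer of 22 | C=C([C@H]1[C@H](O[Si](C)(C)C(C)(C)C)C=C(C)C(=O)[C@@H]1O[Si](CC)(CC)CC)[C@@H](CC=C(C)C)O
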